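**Retrosynthetic overview** (cembrane numbering, see assumption)
1. Target 23 ⇒ open-chain 21: one flask closes the C1–C14 bond (14-membered carbocycle) and the O14–C16 bond (cis-γ-lactone) by indium Barbier allylation/lactonisation of an unprotected α-hydroxy aldehyde carrying a 2-(bromomethyl)enoate. C1 and C14 are set here.
2. 21 ⇒ 18 + 19: bromo-enoate by cross-metathesis, aldehyde by primary-selective oxidation.
3. 18 ⇒ 9 + 14: cis-C6=C7 by Wittig; the oxirane (C3–C4) by Shi epoxidation of the (E)-trisubstituted olefin.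
4. 9 ⇐ (S)-citronellal 1: C12 from the pool, C13 by proline aminoxylation, C8 by SeO2 oxidation/Sharpless epoxidation/hydride opening.
5. 14 ⇐ 4-bromobut-1-yne 10 + allyl bromide 11 (Negishi carboalumination). Ring order: oxirane first, then carbocycle and lactone together.

Assumption: cembrane numbering is used for positions (C1 = ring-fusion CH bearing C15, C14 = lactone O–CH, C13 = CHOH, C12 = CHMe, C8 = C(Me)OH, C6=C7 cis-olefin, C3–C4 oxirane, C15–C17 = acrylate carbons); (S)-citronellal and D-(−)-diethyl tartrate are taken as commercial in high ee.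

**Step 1**
Reactants: 1 (S)-citronellal
Product: 3 (2R,3S)-3,7-dimethyl-2-[(phenylamino)oxy]oct-6-en-1-ol, via aminooxy aldehyde 2 (not isolated)
Conditions: PhNO (0.9 equiv), L-proline (20 mol %), DMSO, rt; then NaBH4, MeOH, 0 °C
Reagents that add atoms: nitrosobenzene O=Nc1ccccc1
Why: Proline-catalysed α-aminoxylation (O-selective nitroso aldol through the L-proline enamine) sets C13 as R under catalyst control next to the resident C12 methyl, and immediate borohydride reduction prevents epimerisation.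

**Step 2**
Reactants: 3 (2R,3S)-3,7-dimethyl-2-[(phenylamino)oxy]oct-6-en-1-ol
Product: 4 (2R,3S)-3,7-dimethyloct-6-ene-1,2-diol
Conditions: Zn dust, AcOH/EtOH (1:4), rt
Reagents that add atoms: none
Why: Dissolving-metal reductive cleavage of the weak N–O bond frees the secondary hydroxyl without touching the olefin or either stereocentre.

**Step 3**
Reactants: 4 (2R,3S)-3,7-dimethyloct-6-ene-1,2-diol
Product: 5 (2R,3S)-1,2-bis[(tert-butyldimethylsilyl)oxy]-3,7-dimethyloct-6-ene
Conditions: TBSOTf (2.4 equiv), 2,6-lutidine, CH2Cl2, 0 °C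
Reagents that add atoms: tert-butyldimethylsilyl trifluoromethanesulfonate CC(C)(C)[Si](C)(C)OS(=O)(=O)C(F)(F)F
Why: Exhaustive O-silylation gives a diol protection that survives steps 4–11 and is later removed by fluoride without acid.

**Step 4**
Reactants: 5 (2R,3S)-1,2-bis[(tert-butyldimethylsilyl)oxy]-3,7-dimethyloct-6-ene
Product: 6 (2E,6S,7R)-7,8-bis[(tert-butyldimethylsilyl)oxy]-2,6-dimethyloct-2-en-1-ol
Conditions: SeO2 (0.3 equiv), t-BuOOH (3 equiv), salicylic acid (10 mol %), CH2Cl2, rt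
Reagents that add atoms: selenium dioxide O=[Se]=O (catalytic oxygen carrier); tert-butyl hydroperoxide CC(C)(C)OO
Why: Sharpless–Umbreit allylic oxidation (ene reaction then [2,3]-sigmatropic shift) hydroxylates selectively the (E)-methyl group of the trisubstituted olefin, turning that methyl into C7.

**Step 5**
Reactants: 6 (2E,6S,7R)-7,8-bis[(tert-butyldimethylsilyl)oxy]-2,6-dimethyloct-2-en-1-ol
Product: 7 {(2R,3R)-3-[(3S,4R)-4,5-bis[(tert-butyldimethylsilyl)oxy]-3-methylpentyl]-2-methyloxiran-2-yl}methanol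
Conditions: Ti(OiPr)4 (10 mol %), D-(−)-diethyl tartrate (12 mol %), t-BuOOH (2 equiv), 4 Å MS, CH2Cl2, −20 °C
Reagents that add atoms: tert-butyl hydroperoxide CC(C)(C)OO
Why: Katsuki–Sharpless asymmetric epoxidation of the 2-methyl (E)-allylic alcohol with the D-tartrate gives the (2R,3R)-epoxy alcohol under reagent control, which fixes the C8 carbinol configuration.

**Step 6**
Reactants: 7 {(2R,3R)-3-[(3S,4R)-4,5-bis[(tert-butyldimethylsilyl)oxy]-3-methylpentyl]-2-methyloxiran-2-yl}methanol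
Product: 8 (2S,6S,7R)-7,8-bis[(tert-butyldimethylsilyl)oxy]-2,6-dimethyloctane-1,2-diol
Conditions: LiAlH4, THF, 0 °C → rt
Reagents that add atoms: none
Why: SN2 hydride opening can occur only at the secondary epoxide carbon (the other is quaternary), so the tertiary C–O stereocentre is kept and the 2-methyl-1,2-diol with C8 = S results.

**Step 7**
Reactants: 8 (2S,6S,7R)-7,8-bis[(tert-butyldimethylsilyl)oxy]-2,6-dimethyloctane-1,2-diol
Product: 9 (2S,6S,7R)-7,8-bis[(tert-butyldimethylsilyl)oxy]-2-hydroxy-2,6-dimethyloctanal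
Conditions: SO3·pyridine, DMSO, Et3N, CH2Cl2, 0 °C
Reagents that add atoms: none
Why: Parikh–Doering oxidation converts only the primary alcohol into the aldehyde under non-acidic conditions, and the α-quaternary aldehyde cannot epimerise.

**Step 8**
Reactants: 10 4-bromobut-1-yne; 11 allyl bromide
Product: 13 (4E)-7-bromo-5-methylhepta-1,4-diene, via alkenylalane 12 (not isolated)
Conditions: Me3Al (2.2 equiv), Cp2ZrCl2 (25 mol %), CH2Cl2, 0 °C → rt; then 11, Pd(PPh3)4 (3 mol %), THF, rt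
Reagents that add atoms: trimethylaluminium C[Al](C)C
Why: Negishi zirconium-catalysed carboalumination adds methyl and aluminium syn across the terminal alkyne (methyl to the internal carbon) and the alkenylalane couples with allyl bromide under zerovalent-palladium catalysis with retention, giving the (E)-trisubstituted C3=C4 olefin while the primary alkyl bromide stays intact.

**Step 9**
Reactants: 13 (4E)-7-bromo-5-methylhepta-1,4-diene
Product: 14 [(3E)-3-methylhepta-3,6-dien-1-yl]triphenylphosphonium bromide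
Conditions: PPh3, MeCN, 80 °C
Reagents that add atoms: triphenylphosphine c1ccc(cc1)P(c1ccccc1)c1ccccc1
Why: SN2 quaternisation of the primary bromide gives the Wittig salt.

**Step 10**
Reactants: 14 [(3E)-3-methylhepta-3,6-dien-1-yl]triphenylphosphonium bromide; 9 (2S,6S,7R)-7,8-bis[(tert-butyldimethylsilyl)oxy]-2-hydroxy-2,6-dimethyloctanal
Product: 16 (2R,3S,7S,8Z,11E)-1,2-bis[(tert-butyldimethylsilyl)oxy]-3,7,11-trimethylpentadeca-8,11,14-trien-7-ol, via ylide 15 (not isolated)
Conditions: 14 (2.4 equiv), NaN(SiMe3)2 (2.3 equiv), THF, −78 → 0 °C; then 9, −78 °C → rt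
Reagents that add atoms: none
Why: Lithium-free Wittig reaction of the non-stabilised ylide passes through the kinetic cis-oxaphosphetane and gives the cis C6=C7 olefin; the extra equivalent of ylide only deprotonates the tertiary hydroxyl, which returns on work-up.

**Step 11**
Reactants: 16 (2R,3S,7S,8Z,11E)-1,2-bis[(tert-butyldimethylsilyl)oxy]-3,7,11-trimethylpentadeca-8,11,14-trien-7-ol
Product: 17 (2R,3S,7S,8Z)-1,2-bis[(tert-butyldimethylsilyl)oxy]-3,7-dimethyl-10-[(2R,3R)-2-methyl-3-(prop-2-en-1-yl)oxiran-2-yl]dec-8-en-7-ol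
Conditions: D-fructose-derived Shi ketone (0.3 equiv), KHSO5 (1.5 equiv, as the triple salt 2KHSO5·KHSO4·K2SO4), K2CO3, Bu4NHSO4 (cat.), MeCN/dimethoxymethane/aq. Na2B4O7 buffer (pH 10.5), 0 °C
Reagents that add atoms: potassium peroxymonosulfate [K+].[O-]S(=O)(=O)OO
Why: Shi asymmetric epoxidation (chiral dioxirane, spiro transition state) reacts fastest with the electron-rich (E)-trisubstituted olefin, leaving the hindered cis and the terminal olefins, and the D-fructose-derived ketone gives the (R,R)-oxirane (C3, C4).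

**Step 12**
Reactants: 17 (2R,3S,7S,8Z)-1,2-bis[(tert-butyldimethylsilyl)oxy]-3,7-dimethyl-10-[(2R,3R)-2-methyl-3-(prop-2-en-1-yl)oxiran-2-yl]dec-8-en-7-ol
Product: 18 (2R,3S,7S,8Z)-3,7-dimethyl-10-[(2R,3R)-2-methyl-3-(prop-2-en-1-yl)oxiran-2-yl]dec-8-ene-1,2,7-triol
Conditions: Bu4NF (3 equiv), THF, 0 °C → rt
Reagents that add atoms: none
Why: Fluoride-induced desilylation frees the 1,2-diol under non-acidic conditions, which the oxirane and the tertiary allylic alcohol tolerate.

**Step 13**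
Reactants: 18 (2R,3S,7S,8Z)-3,7-dimethyl-10-[(2R,3R)-2-methyl-3-(prop-2-en-1-yl)oxiran-2-yl]dec-8-ene-1,2,7-triol; 19 methyl 2-(bromomethyl)prop-2-enoate
Product: 20 methyl (2Z)-2-(bromomethyl)-4-{(2R,3R)-3-methyl-3-[(2Z,4S,8S,9R)-4,9,10-trihydroxy-4,8-dimethyldec-2-en-1-yl]oxiran-2-yl}but-2-enoate
Conditions: 19 (5 equiv), second-generation Hoveyda–Grubbs catalyst RuCl2(=CH-C6H4-2-OiPr)(H2IMes) (7 mol %), 1,4-benzoquinone (10 mol %), CH2Cl2, 40 °C
Reagents that add atoms: none
Why: Olefin cross-metathesis of the unhindered terminal olefin with a non-homodimerising 2-substituted acrylate gives the trisubstituted enoate with the chain trans to the ester; the hindered cis olefin is spared, ring-closing onto it is impossible because C2 and C5 are trans on the oxirane, and either enoate geometry gives the same allylindium in step 14.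

**Step 14**
Reactants: 20 methyl (2Z)-2-(bromomethyl)-4-{(2R,3R)-3-methyl-3-[(2Z,4S,8S,9R)-4,9,10-trihydroxy-4,8-dimethyldec-2-en-1-yl]oxiran-2-yl}but-2-enoate
Product: 23 (1S,3R,4R,6Z,8S,12S,13R,14R)-3,4-epoxy-8,13-dihydroxycembra-6,15(17)-dien-16,14-olide, via hydroxy aldehyde 21 (not isolated), via seco hydroxy ester 22 (not isolated)
Conditions: TEMPO (0.1 equiv), PhI(OAc)2 (1.05 equiv), NaHCO3, CH2Cl2, 0 °C → rt; then dilute with THF/H2O (3:1) to 2 mM, In powder (4 equiv), rt; pH 7 work-up, silica gel/CH2Cl2 to complete lactonisation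
Reagents that add atoms: none
Why: Proposed new method: the nitroxyl-catalysed oxidation touches only the primary carbinol, trivalent indium chelates O13 and the carbonyl oxygen of the resulting 13-hydroxy aldehyde so that the allylindium formed from the allylic bromide adds through its γ-carbon (C1) to the chelate face anti to the C12 branch (C14 = R, 13,14-syn) via a chair transition state that places the C2 substituent syn to the new carbinol (C1 = S), and the syn γ-hydroxy ester then expels methanol to give the cis-fused α-methylene-γ-lactone (five-membered closure on O14 is kinetically preferred over six-membered closure on O13), so carbocycle and lactone close in the same flask; the closest known chemistry is the aqueous indium Barbier addition of (Z)-2-(bromomethyl)alk-2-enoates to unprotected α-hydroxy aldehydes (chelation-controlled syn,syn adducts) and the zinc- or chromium-mediated Barbier macrocyclisation of ω-formyl 2-(bromomethyl)acrylates to fused α-methylene lactones.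

**Compound list**
1 | (S)-citronellal, (3S)-3,7-dimethyloct-6-enal | O=CC[C@@H](C)CCC=C(C)C | starting material
2 | (2R,3S)-3,7-dimethyl-2-[(phenylamino)oxy]oct-6-enal | O=C[C@H](ONc1ccccc1)[C@@H](C)CCC=C(C)C | intermediate
3 | (2R,3S)-3,7-dimethyl-2-[(phenylamino)oxy]oct-6-en-1-ol | OC[C@H](ONc1ccccc1)[C@@H](C)CCC=C(C)C | intermediate
4 | (2R,3S)-3,7-dimethyloct-6-ene-1,2-diol | OC[C@H](O)[C@@H](C)CCC=C(C)C | intermediate
5 | (2R,3S)-1,2-bis[(tert-butyldimethylsilyl)oxy]-3,7-dimethyloct-6-ene | CC(C)(C)[Si](C)(C)OC[C@H](O[Si](C)(C)C(C)(C)C)[C@@H](C)CCC=C(C)C | intermediate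
6 | (2E,6S,7R)-7,8-bis[(tert-butyldimethylsilyl)oxy]-2,6-dimethyloct-2-en-1-ol | CC(C)(C)[Si](C)(C)OC[C@H](O[Si](C)(C)C(C)(C)C)[C@@H](C)CC/C=C(\C)CO | intermediate
7 | {(2R,3R)-3-[(3S,4R)-4,5-bis[(tert-butyldimethylsilyl)oxy]-3-methylpentyl]-2-methyloxiran-2-yl}methanol | CC(C)(C)[Si](C)(C)OC[C@H](O[Si](C)(C)C(C)(C)C)[C@@H](C)CC[C@H]1O[C@]1(C)CO | intermediate
8 | (2S,6S,7R)-7,8-bis[(tert-butyldimethylsilyl)oxy]-2,6-dimethyloctane-1,2-diol | CC(C)(C)[Si](C)(C)OC[C@H](O[Si](C)(C)C(C)(C)C)[C@@H](C)CCC[C@](C)(O)CO | intermediate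
9 | (2S,6S,7R)-7,8-bis[(tert-butyldimethylsilyl)oxy]-2-hydroxy-2,6-dimethyloctanal | CC(C)(C)[Si](C)(C)OC[C@H](O[Si](C)(C)C(C)(C)C)[C@@H](C)CCC[C@](C)(O)C=O | intermediate
10 | 4-bromobut-1-yne | C#CCCBr | starting material
11 | allyl bromide (3-bromoprop-1-ene) | C=CCBr | starting material
12 | [(1E)-4-bromo-2-methylbut-1-en-1-yl]dimethylalane | C[Al](C)/C=C(\C)CCBr | intermediate
13 | (4E)-7-bromo-5-methylhepta-1,4-diene | BrCC/C(C)=C/CC=C | intermediate
14 | [(3E)-3-methylhepta-3,6-dien-1-yl]triphenylphosphonium bromide | [Br-].C=CC/C=C(\C)CC[P+](c1ccccc1)(c1ccccc1)c1ccccc1 | intermediate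
15 | [(3E)-3-methylhepta-3,6-dien-1-ylidene]triphenylphosphorane | C=CC/C=C(\C)CC=P(c1ccccc1)(c1ccccc1)c1ccccc1 | intermediate
16 | (2R,3S,7S,8Z,11E)-1,2-bis[(tert-butyldimethylsilyl)oxy]-3,7,11-trimethylpentadeca-8,11,14-trien-7-ol | CC(C)(C)[Si](C)(C)OC[C@H](O[Si](C)(C)C(C)(C)C)[C@@H](C)CCC[C@](C)(O)/C=C\C/C(C)=C/CC=C | intermediate
17 | (2R,3S,7S,8Z)-1,2-bis[(tert-butyldimethylsilyl)oxy]-3,7-dimethyl-10-[(2R,3R)-2-methyl-3-(prop-2-en-1-yl)oxiran-2-yl]dec-8-en-7-ol | CC(C)(C)[Si](C)(C)OC[C@H](O[Si](C)(C)C(C)(C)C)[C@@H](C)CCC[C@](C)(O)/C=C\C[C@@]1(C)O[C@@H]1CC=C | intermediate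
18 | (2R,3S,7S,8Z)-3,7-dimethyl-10-[(2R,3R)-2-methyl-3-(prop-2-en-1-yl)oxiran-2-yl]dec-8-ene-1,2,7-triol | OC[C@H](O)[C@@H](C)CCC[C@](C)(O)/C=C\C[C@@]1(C)O[C@@H]1CC=C | intermediate
19 | methyl 2-(bromomethyl)prop-2-enoate | C=C(CBr)C(=O)OC | starting material
20 | methyl (2Z)-2-(bromomethyl)-4-{(2R,3R)-3-methyl-3-[(2Z,4S,8S,9R)-4,9,10-trihydroxy-4,8-dimethyldec-2-en-1-yl]oxiran-2-yl}but-2-enoate | OC[C@H](O)[C@@H](C)CCC[C@](C)(O)/C=C\C[C@@]1(C)O[C@@H]1C/C=C(\CBr)C(=O)OC | intermediate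
21 | methyl (2Z)-2-(bromomethyl)-4-{(2R,3R)-3-[(2Z,4S,8S,9R)-4,9-dihydroxy-4,8-dimethyl-10-oxodec-2-en-1-yl]-3-methyloxiran-2-yl}but-2-enoate | O=C[C@H](O)[C@@H](C)CCC[C@](C)(O)/C=C\C[C@@]1(C)O[C@@H]1C/C=C(\CBr)C(=O)OC | intermediate
22 | methyl 2-[(1R,3Z,5S,9S,10R,11R,12S,14R)-5,10,11-trihydroxy-1,5,9-trimethyl-15-oxabicyclo[12.1.0]pentadec-3-en-12-yl]prop-2-enoate | O[C@H]1[C@H](O)[C@@H](C)CCC[C@](C)(O)/C=C\C[C@@]2(C)O[C@@H]2C[C@H]1C(=C)C(=O)OC | intermediate
23 | (1S,3R,4R,6Z,8S,12S,13R,14R)-3,4-epoxy-8,13-dihydroxycembra-6,15(17)-dien-16,14-olide (CNP0304380.1) | C=C1C(=O)O[C@H]2[C@H](O)[C@@H](C)CCC[C@](C)(O)/C=C\C[C@@]3(C)O[C@@H]3C[C@@H]12 | target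

**Step count and risk**
Total steps: 14. Longest linear sequence: 12 (steps 1–7 and 10–14, from 1).

Most likely to fail, step 14 (one-pot oxidation/indium macrocyclisation/lactonisation). The oxirane, which the C8 hydroxyl can attack under Lewis-acidic conditions, may not survive trivalent indium, and the closure may oligomerise or give the wrong C1/C14 diastereomer. The fallback installs the oxirane last and sets out from 16. Desilylation with Bu4NF gives (2R,3S,7S,8Z,11E)-3,7,11-trimethylpentadeca-8,11,14-triene-1,2,7-triol F1. Cross-metathesis with 19 under the conditions of step 13 gives methyl (2Z,5E,8Z,10S,14S,15R)-2-(bromomethyl)-10,15,16-trihydroxy-6,10,14-trimethylhexadeca-2,5,8-trienoate F2. The same oxidation/indium closure on this oxirane-free substrate gives (1S,3E,6Z,8S,12S,13R,14R)-8,13-dihydroxycembra-3,6,15(17)-trien-16,14-olide F3. A final Shi epoxidation (same ketone, KHSO5, buffer near pH 8–9, 0 °C, short contact) of the only electron-rich non-cis olefin, C3=C4, returns to 23; the exo-methylene lactone is inert to the dioxirane. The step count is unchanged.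

Second, step 13 (cross-metathesis with the hindered, electron-poor bromide 19 on a polyol). If 19 does not engage, the halogen is no longer carried through the metathesis. From 18, cross-metathesis with methyl 2-(hydroxymethyl)prop-2-enoate (a hydroxyl-assisted, less deactivated partner) gives methyl (2E)-2-(hydroxymethyl)-4-{(2R,3R)-3-methyl-3-[(2Z,4S,8S,9R)-4,9,10-trihydroxy-4,8-dimethyldec-2-en-1-yl]oxiran-2-yl}but-2-enoate F4. Its primary allylic hydroxyl alone is then substituted under Corey–Kim conditions (N-bromosuccinimide, Me2S, CH2Cl2, −20 °C), returning to 20.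

Third, step 10 (Wittig reaction on a free tertiary α-hydroxy aldehyde; Z-selectivity and α-ketol rearrangement are the concerns). The fallback makes the cis olefin by alkyne semihydrogenation instead and sets out from 9. Seyferth–Gilbert homologation with dimethyl (1-diazo-2-oxopropyl)phosphonate, K2CO3 and MeOH gives (3S,7S,8R)-8,9-bis[(tert-butyldimethylsilyl)oxy]-3,7-dimethylnon-1-yn-3-ol F5. Separately, carboalumination of prop-2-yn-1-ol (Me3Al, Cp2ZrCl2) and coupling with 11 under Pd(PPh3)4 gives (2E)-2-methylhexa-2,5-dien-1-ol F6, which PBr3 converts into (2E)-1-bromo-2-methylhexa-2,5-diene F7. Copper-mediated coupling of F5 with F7 (CuI, Cs2CO3, NaI, DMF) gives (2R,3S,7S,11E)-1,2-bis[(tert-butyldimethylsilyl)oxy]-3,7,11-trimethylpentadeca-11,14-dien-8-yn-7-ol F8. Semihydrogenation (H2, Pd on CaCO3 poisoned with Pb(OAc)2, quinoline) returns to 16.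

**Further compounds**
F1 | step 14 | (2R,3S,7S,8Z,11E)-3,7,11-trimethylpentadeca-8,11,14-triene-1,2,7-triol | OC[C@H](O)[C@@H](C)CCC[C@](C)(O)/C=C\C/C(C)=C/CC=C
F2 | step 14 | methyl (2Z,5E,8Z,10S,14S,15R)-2-(bromomethyl)-10,15,16-trihydroxy-6,10,14-trimethylhexadeca-2,5,8-trienoate | OC[C@H](O)[C@@H](C)CCC[C@](C)(O)/C=C\C/C(C)=C/C/C=C(\CBr)C(=O)OC
F3 | step 14 | (1S,3E,6Z,8S,12S,13R,14R)-8,13-dihydroxycembra-3,6,15(17)-trien-16,14-olide | C=C1C(=O)O[C@H]2[C@H](O)[C@@H](C)CCC[C@](C)(O)/C=C\C/C(C)=C/C[C@@H]12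
F4 | step 13 | methyl (2E)-2-(hydroxymethyl)-4-{(2R,3R)-3-methyl-3-[(2Z,4S,8S,9R)-4,9,10-trihydroxy-4,8-dimethyldec-2-en-1-yl]oxiran-2-yl}but-2-enoate | OC[C@H](O)[C@@H](C)CCC[C@](C)(O)/C=C\C[C@@]1(C)O[C@@H]1C/C=C(\CO)C(=O)OC
F5 | step 10 | (3S,7S,8R)-8,9-bis[(tert-butyldimethylsilyl)oxy]-3,7-dimethylnon-1-yn-3-ol | CC(C)(C)[Si](C)(C)OC[C@H](O[Si](C)(C)C(C)(C)C)[C@@H](C)CCC[C@](C)(O)C#C
F6 | step 10 | (2E)-2-methylhexa-2,5-dien-1-ol | OC/C(C)=C/CC=C
F7 | step 10 | (2E)-1-bromo-2-methylhexa-2,5-diene | BrC/C(C)=C/CC=C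
F8 | step 10 | (2R,3S,7S,11E)-1,2-bis[(tert-butyldimethylsilyl)oxy]-3,7,11-trimethylpentadeca-11,14-dien-8-yn-7-ol | CC(C)(C)[Si](C)(C)OC[C@H](O[Si](C)(C)C(C)(C)C)[C@@H](C)CCC[C@](C)(O)C#CC/C(C)=C/CC=C
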